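3 questions stand on these flasks: two orders of the first rate, and a share of target in a flask charged with target.

the same everywhere: catalyst 0.0240 M

| charge | starting material | partner | target | time |
|---|---|---|---|---|
| west | 0.800 M | 2.00 M |  |  |
| north | 0.320 M | 1.52 M |  |  |
| east | 0.800 M | 1.00 M |  |  |
| north-west | 1.60 M | 2.00 M |  |  |
| south-west | 0.800 M | 2.00 M | 0.800 M | 53 min |

| west run: time / min | west run: [target] / M | north run: time / min | north run: [target] / M | east run: time / min | east run: [target] / M | north-west run: time / min | north-west run: [target] / M |
|---|---|---|---|---|---|---|---|
| 6.6 | 0.084 | 6.6 | 0.074 | 6.6 | 0.032 | 6.6 | 0.069 |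
| 13 | 0.142 | 13 | 0.132 | 13 | 0.081 | 13 | 0.117 |
| 20 | 0.199 | 20 | 0.185 | 20 | 0.103 | 20 | 0.165 |
| 26 | 0.237 | 26 | 0.193 | 26 | 0.134 | 26 | 0.209 |
| 33 | 0.276 | 33 | 0.198 | 33 | 0.140 | 33 | 0.231 |
| 40 | 0.321 | 40 | 0.166 | 40 | 0.157 | 40 | 0.244 |
| 46 | 0.337 | 46 | 0.125 | 46 | 0.167 | 46 | 0.279 |
| 53 | 0.343 | 53 | 0.108 | 53 | 0.178 | 53 | 0.288 |

(standard deviation of a reading: 0.008 M)

- the power of [partner] that the first rate follows, about the charge of the west run; measure it at two percent of starting material made into target
- the power of [starting material] that the first rate follows, about the charge of the west run; measure it at two percent of starting material made into target (one fixed amount of target, the same in the runs compared)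
- target in the south-west run at 53 min, as a share of the starting material charged

- Overall: starting material + partner -> target, with catalyst as catalyst.
- Constant volume, constant temperature.
- What is held in complexes is read along with the free species.
- An order is taken over about fifteen percent of the charge, up and down.
- A share of target counts the target that was charged too.

My own reckoning is for the third question, and it follows the north run in slow motion.

1. First instants. The north run holds 0.320 M of starting material, less than the 1.52 M of partner, so starting material is the limiting reagent. The first reading gives 0.0112 M min⁻¹ of net target formation.

2. Middle. The highest north reading is 0.198 M at 33 min, which is below the charge of starting material. Target is therefore being lost on the way up.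

3. End. By 53 min the north reading has sunk to 0.108 M. Taking this tail as first-order decay gives a loss constant k, the fraction of target lost per minute, of 0.0303 min⁻¹, with a scatter of 0.00422 min⁻¹. From k follows the survival share s, the fraction of the target present at the start that still stands after 53 min: 20.1%.

4. Second round. Putting k back over the rising part of the north run, the target lost by 33 min comes to 0.137 M. The target made is then 0.335 M against a charge of 0.320 M. The excess of 0.0150 M is smaller than the 0.0191 M that the scatter of k carries into the target lost, so the tail is read as decay with little formation in it.

5. South-west run. If target takes no part in its own formation, this flask is the west run plus charged target decaying beside it. That gives 0.343 M plus 0.161 M, or 0.504 M, a share of 62.9%.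

The forecast gives 1 for partner, −0.2 for starting material and 75% for the share, holding that “target is truly consumed”. Its share stands 12 percentage points above mine, and I add no orders of my own.

The simulation gives orders of 0.85 and −0.24, and 68.6%, which is 0.549 M of target in the south-west run. In the scheme, target enters no complex and leaves by one first-order step.

    catalyst + starting material ⇌ catalyst-substrate complex, settled at all times (17.00 L mol⁻¹)
    catalyst + partner ⇌ catalyst-reagent complex, settled at all times (0.2170 L mol⁻¹)
    catalyst-substrate complex + catalyst-reagent complex → target + 2 catalyst (360.6 L mol⁻¹ min⁻¹)
    2 starting material ⇌ idle substrate dimer, settled at all times (8.000 L mol⁻¹)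
    target → decomposed product (0.02670 min⁻¹)

Taking away the west reading leaves 0.206 M of charged target, a share of 25.7% against s of 20.1%. In the east run, the rate of 0.0068 M min⁻¹ held steady against the scheme's loss constant of 0.0267 min⁻¹ has a steady level of 0.255 M, and the share 75.7% of that level gives 0.193 M at 53 min, above the reading of 0.178 M.

(The numbers in the tables are calculated from invented constants; the scatter is artificial.)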